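**Plan**

- Retrosynthesis: cut both interflavan bonds (upper C4–middle C8, middle C4–lower C8). In the upper unit, also cut the C3–O bond and C4–C4a and rejoin C3 to C4a, which turns its pyran ring C into the furan ring of a 2-aryl-2,3-dihydrobenzofuran whose C3 carries the future C4 as an exocyclic gem-diacetate carbon.
- Enabling feature: in the upper unit C3 (oxygen) and C4 (bonded to C4a of ring A) are vicinal, and ring A has oxygen at C5, C7 and C8a. Ring A therefore shifts readily from C3 to a cationic exocyclic carbon, which inserts that carbon into the O1–C2–C3–C3a–C7a ring (five to six atoms); the second acetoxy group delivers the C3 oxygen and leaves a C4 cation for arylation.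
- Forward, upper unit: 5,7-dihydroxychromone → benzyl ether → (2S)-flavanone by asymmetric 1,4-addition → oxidative ring contraction to the trans-dihydrobenzofuran ester → aldehyde → acylal.
- Forward, lower dimer: benzylated (+)-gallocatechin C4 ether and benzylated (+)-catechin are tied through a glutarate and coupled intramolecularly (3,4-cis, 4β→8). The key step then expands the ring and forges the upper 4α→8 bond; ester cleavage and hydrogenolysis finish.
- Stereochemistry: upper C2 from the [Rh(OH)(cod)]2/(S)-MeO-F12-BIPHEP catalyst; upper C3 and C4 from the stereospecific aryl shift/acetoxonium sequence; middle and lower C2/C3 from the two natural flavan-3-ols; middle C4 from the tether.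

Key step: step 12

Assumption: (+)-gallocatechin is taken as the commercial (2R,3S) enantiomer. With (S)-MeO-F12-BIPHEP [(S)-6,6'-dimethoxy-2,2'-bis{bis(3,4,5-trifluorophenyl)phosphino}biphenyl] the aryl group is assumed to add to the chromone face that gives the (2S)-flavanone, by analogy with (S)-biaryl bisphosphines on cyclic enones; if the sense is the opposite, the (R)-ligand is used.

**Route**

Step 1
Reactants: 1 5,7-dihydroxychromone
Product: 2 5,7-bis(benzyloxy)chromone
Conditions: BnBr, K2CO3, n-Bu4NI (cat.), DMF, 80 °C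
Reagents that add atoms: benzyl bromide, BrCc1ccccc1
Why: Williamson etherification of both phenols, in which heat and iodide catalysis overcome the hydrogen bond of the 5-OH to the carbonyl and the chromone ring tolerates anhydrous carbonate.

Step 2
Reactants: 2 5,7-bis(benzyloxy)chromone; 3 [3,4-bis(benzyloxy)phenyl]boronic acid
Product: 4 (2S)-5,7,3',4'-tetrakis(benzyloxy)flavanone
Conditions: [Rh(OH)(cod)]2 (cat.), (S)-MeO-F12-BIPHEP, toluene/H2O, 40 °C
Reagents that add atoms: none
Why: Rhodium-catalysed asymmetric 1,4-addition of an arylboronic acid to a chromone (Hayashi–Miyaura type), in which the electron-poor chiral bisphosphine keeps the aryl-rhodium species reactive towards the donor-substituted chromone and delivers the aryl group to one enantioface to set C2, while the near-neutral medium avoids ring opening to the chalcone.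

Step 3
Reactants: 4 (2S)-flavanone
Product: 5 methyl (2S,3S)-2-aryl-4,6-bis(benzyloxy)-2,3-dihydrobenzofuran-3-carboxylate (2,3-trans)
Conditions: PhI(OAc)2, H2SO4, HC(OMe)3, rt; aqueous NaHCO3 work-up
Reagents that add atoms: trimethyl orthoformate, COC(OC)OC
Why: Known oxidative ring contraction of flavanones with a trivalent iodine reagent in trimethyl orthoformate, in which the enol ether formed in situ is iodinated at C3 anti to the 2-aryl group, ring A shifts from C4 to C3 with loss of iodobenzene and C4 ends as the ester carbon, so that C2 is untouched and the 2,3-trans ester results.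

Step 4
Reactants: 5 trans ester
Product: 6 (2S,3S)-2-aryl-4,6-bis(benzyloxy)-2,3-dihydrobenzofuran-3-carbaldehyde
Conditions: i-Bu2AlH (1.1 equiv), toluene/CH2Cl2, −78 °C; aqueous potassium sodium tartrate (KNaC4H4O6) work-up
Reagents that add atoms: none
Why: Partial reduction of an α-branched methyl ester, whose tetrahedral aluminium hemiacetal is stable at −78 °C and releases the aldehyde only on work-up, with the cold neutral work-up guarding against β-elimination of the ring oxygen.

Step 5
Reactants: 6 aldehyde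
Product: 7 [(2S,3S)-2-aryl-4,6-bis(benzyloxy)-2,3-dihydrobenzofuran-3-yl]methanediyl diacetate (acylal)
Conditions: Ac2O, FeCl3 (cat.), CH2Cl2, −20 °C, short reaction time
Reagents that add atoms: acetic anhydride, CC(=O)OC(C)=O
Why: Lewis-acid-catalysed acylal formation from an aldehyde and acetic anhydride, which locks the enolisable β-aryloxy aldehyde and installs on the exocyclic carbon both the leaving group and the internal oxygen nucleophile needed in step 12 without touching a stereocentre.

Step 6
Reactants: 8 (+)-catechin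
Product: 9 5,7,3',4'-tetra-O-benzyl-(+)-catechin
Conditions: BnBr, K2CO3, DMF, 0 °C to rt
Reagents that add atoms: benzyl bromide, BrCc1ccccc1
Why: Williamson etherification that is selective for the four phenols over the secondary 3-OH under carbonate conditions.

Step 7
Reactants: 10 (+)-gallocatechin
Product: 11 5,7,3',4',5'-penta-O-benzyl-(+)-gallocatechin
Conditions: BnBr, K2CO3, DMF, 0 °C to rt, argon
Reagents that add atoms: benzyl bromide, BrCc1ccccc1
Why: The same phenol-selective Williamson etherification, run cold and under argon to protect the oxidation-prone pyrogallol ring.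

Step 8
Reactants: 11 penta-O-benzylgallocatechin
Product: 12 (2R,3S,4S)-4-(2-ethoxyethoxy)-penta-O-benzylgallocatechin
Conditions: DDQ, 2-ethoxyethanol, CH2Cl2, rt
Reagents that add atoms: 2-ethoxyethanol, CCOCCO
Why: DDQ benzylic oxidation at C4 (hydride abstraction to the ring A-stabilised cation) with capture by the alcohol from the face anti to ring B, the established way to C4-activated benzylated flavan-3-ols.

Step 9
Reactants: 9 tetra-O-benzylcatechin
Product: 13 3-O-(4-carboxybutanoyl)-tetra-O-benzylcatechin (hemiglutarate)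
Conditions: glutaric anhydride, DMAP (cat.), pyridine, CH2Cl2, rt
Reagents that add atoms: glutaric anhydride, O=C1CCCC(=O)O1
Why: DMAP-catalysed opening of a cyclic anhydride by the only free hydroxyl, which attaches the tether as a half ester.

Step 10
Reactants: 13 hemiglutarate; 12 C4 ether
Product: 14 mixed glutarate diester linking the 3-oxygen of the tetra-O-benzylcatechin unit to the 3-oxygen of the penta-O-benzylgallocatechin C4 ether
Conditions: DCC, DMAP (cat.), CH2Cl2, rt
Reagents that add atoms: none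
Why: Steglich esterification of the free 3-OH of the C4 ether with the tether carboxylic acid under neutral conditions that leave the acid-labile C4 ether intact.

Step 11
Reactants: 14 tethered diester
Product: 16 macrocyclic glutarate-bridged penta-O-benzylgallocatechin-(4β→8)-tetra-O-benzylcatechin, via flavan-4-yl cation triflate 15 (not isolated)
Conditions: TMSOTf (0.3 equiv), CH2Cl2 (2 mM), −20 °C; Et3N quench
Reagents that add atoms: none
Why: Lewis-acid ionisation of the C4 ether and intramolecular Friedel–Crafts alkylation by C8 of the tethered catechin, in which the short 3-O to 3-O glutarate tether forces attack on the C4 face syn to the 3-acyloxy group (3,4-cis, 4β) against the usual anti preference, as precedented for the catechin/catechin pair.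

Step 12
Reactants: 7 acylal; 16 macrocyclic dimer (2 equiv)
Product: 18 glutarate-bridged 3-O-acetyl-protected trimer, via acetoxonium triflate 17 (not isolated)
Conditions: TMSOTf (0.3 equiv), 4 Å molecular sieves, CH2Cl2, −78 to −20 °C; Et3N quench
Reagents that add atoms: none
Why: Proposed new method: TMSOTf ionises one acetate of acylal 7, and ring A, whose ipso carbon C3a lies over the exocyclic acyloxycarbenium carbon and is activated by oxygen at both ortho positions and at the para position, bridges to it (1,2-aryl shift through a phenonium-type transition state) while the carbonyl oxygen of the remaining acetoxy group attacks C3 from the rear and cuts the C3–C3a bond, so that the exocyclic carbon is inserted between C3 and ring A and the five-membered furan ring becomes the six-membered pyran ring C, held as the cis-fused acetoxonium ion 17. Ion 17 is the 3-O-acyl-bridged form of the flavan-4-yl cation and is attacked at C4 by C8 of the upper ring A of 16 in a Friedel–Crafts alkylation, which gives 18 and passes the proton to acetate. The closest known reactions are the reverse 1,2-aryl-shift ring contraction of flavanones used in step 3, aryl-assisted solvolysis with capture by a neighbouring acyloxy group (Woodward–Prévost-type acetoxonium formation) and the Lewis-acid coupling of 3-O-acyl-4-alkoxyflavans with flavan nucleophiles. The pyran ring arises by ring expansion (3-exo bridging of the ipso carbon followed by cleavage of the old ring bond), and the temporary dioxolanylium ring by 5-exo-tet attack of the carbonyl oxygen at C3. C2 is carried over from 7, C3 is set by inversion at the migration origin, which from the 2,3-trans acylal places the oxygen trans to the 2-aryl group, and C4 is set by attack of the arene anti to the cis-fused dioxolanylium ring (3,4-trans). The step needs the aryl shift to outrun 1,2-hydride shift and direct arylation of the exocyclic carbon, which the intramolecular, strongly donating ring A and the built-in acetoxy nucleophile should secure, and it needs C8 over C6 selectivity in 16, which rests on the usual preference of benzylated 4→8 dimers for C8 of their upper unit, with excess 16 and low temperature holding back self-condensation.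

Step 13
Reactants: 18 protected trimer
Product: 19 trideca-O-benzyl catechin-(4α→8)-gallocatechin-(4β→8)-catechin
Conditions: NaOMe (cat.), MeOH/THF, rt to 40 °C
Reagents that add atoms: none
Why: Zemplén transesterification removes the acetate and opens the glutarate bridge without touching benzyl ethers or any stereocentre, since no centre in 18 is base-labile.

Step 14
Reactants: 19 trideca-O-benzyl trimer
Product: 20 catechin-(4α→8)-gallocatechin-(4β→8)-catechin (target)
Conditions: H2 (1 atm), Pd(OH)2/C, THF/MeOH/H2O, rt; filtration and freeze-drying under argon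
Reagents that add atoms: none
Why: Neutral hydrogenolysis of all thirteen benzyl ethers, under which the interflavan bonds and the benzylic ring C–O bonds of proanthocyanidins are known to survive.

**Compound list**

1 | 5,7-dihydroxy-4H-chromen-4-one | O=c1ccoc2cc(O)cc(O)c12 | starting material
2 | 5,7-bis(benzyloxy)-4H-chromen-4-one | O=c1ccoc2cc(OCc3ccccc3)cc(OCc3ccccc3)c12 | intermediate
3 | [3,4-bis(benzyloxy)phenyl]boronic acid | OB(O)c1ccc(OCc2ccccc2)c(OCc2ccccc2)c1 | starting material
4 | (2S)-5,7-bis(benzyloxy)-2-[3,4-bis(benzyloxy)phenyl]-2,3-dihydro-4H-chromen-4-one | c3ccccc3COc1cc(OCc3ccccc3)c2c(c1)O[C@H](c1ccc(OCc3ccccc3)c(OCc3ccccc3)c1)CC2=O | intermediate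
5 | methyl (2S,3S)-4,6-bis(benzyloxy)-2-[3,4-bis(benzyloxy)phenyl]-2,3-dihydro-1-benzofuran-3-carboxylate (2,3-trans) | c3ccccc3COc1cc(OCc3ccccc3)c2c(c1)O[C@H](c1ccc(OCc3ccccc3)c(OCc3ccccc3)c1)[C@H]2C(=O)OC | intermediate
6 | (2S,3S)-4,6-bis(benzyloxy)-2-[3,4-bis(benzyloxy)phenyl]-2,3-dihydro-1-benzofuran-3-carbaldehyde | c3ccccc3COc1cc(OCc3ccccc3)c2c(c1)O[C@H](c1ccc(OCc3ccccc3)c(OCc3ccccc3)c1)[C@H]2C=O | intermediate
7 | [(2S,3S)-4,6-bis(benzyloxy)-2-[3,4-bis(benzyloxy)phenyl]-2,3-dihydro-1-benzofuran-3-yl]methanediyl diacetate | c3ccccc3COc1cc(OCc3ccccc3)c2c(c1)O[C@H](c1ccc(OCc3ccccc3)c(OCc3ccccc3)c1)[C@H]2C(OC(C)=O)OC(C)=O | intermediate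
8 | (+)-catechin, (2R,3S) | O[C@H]1Cc2c(O)cc(O)cc2O[C@@H]1c1ccc(O)c(O)c1 | starting material
9 | 5,7,3',4'-tetra-O-benzyl-(+)-catechin | O[C@H]1Cc2c(OCc3ccccc3)cc(OCc3ccccc3)cc2O[C@@H]1c1ccc(OCc3ccccc3)c(OCc3ccccc3)c1 | intermediate
10 | (+)-gallocatechin, (2R,3S) | O[C@H]1Cc2c(O)cc(O)cc2O[C@@H]1c1cc(O)c(O)c(O)c1 | starting material
11 | 5,7,3',4',5'-penta-O-benzyl-(+)-gallocatechin | O[C@H]1Cc2c(OCc3ccccc3)cc(OCc3ccccc3)cc2O[C@@H]1c1cc(OCc3ccccc3)c(OCc3ccccc3)c(OCc3ccccc3)c1 | intermediate
12 | (2R,3S,4S)-4-(2-ethoxyethoxy)-5,7,3',4',5'-penta-O-benzylgallocatechin (4β ether, 3,4-cis) | O[C@H]1[C@@H](OCCOCC)c2c(OCc3ccccc3)cc(OCc3ccccc3)cc2O[C@@H]1c1cc(OCc3ccccc3)c(OCc3ccccc3)c(OCc3ccccc3)c1 | intermediate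
13 | 5-oxo-5-{[(2R,3S)-5,7-bis(benzyloxy)-2-[3,4-bis(benzyloxy)phenyl]chroman-3-yl]oxy}pentanoic acid (3-O-hemiglutarate of tetra-O-benzylcatechin) | OC(=O)CCCC(=O)O[C@H]1Cc2c(OCc3ccccc3)cc(OCc3ccccc3)cc2O[C@@H]1c1ccc(OCc3ccccc3)c(OCc3ccccc3)c1 | intermediate
14 | pentanedioate (glutarate) diester linking the 3-oxygen of tetra-O-benzylcatechin to the 3-oxygen of 4-(2-ethoxyethoxy)-penta-O-benzylgallocatechin | O=C(CCCC(=O)O[C@H]1Cc2c(OCc3ccccc3)cc(OCc3ccccc3)cc2O[C@@H]1c1ccc(OCc3ccccc3)c(OCc3ccccc3)c1)O[C@H]4[C@@H](OCCOCC)c5c(OCc3ccccc3)cc(OCc3ccccc3)cc5O[C@@H]4c1cc(OCc3ccccc3)c(OCc3ccccc3)c(OCc3ccccc3)c1 | intermediate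
15 | C4 (flavan-4-yl) cation of the tethered diester as its triflate, not isolated | O=C(CCCC(=O)O[C@H]1Cc2c(OCc3ccccc3)cc(OCc3ccccc3)cc2O[C@@H]1c1ccc(OCc3ccccc3)c(OCc3ccccc3)c1)O[C@H]4[CH+]c5c(OCc3ccccc3)cc(OCc3ccccc3)cc5O[C@@H]4c1cc(OCc3ccccc3)c(OCc3ccccc3)c(OCc3ccccc3)c1.[O-]S(=O)(=O)C(F)(F)F | intermediate
16 | macrocyclic 3-O,3-O-glutarate of penta-O-benzylgallocatechin-(4β→8)-tetra-O-benzylcatechin (upper unit 2,3-trans-3,4-cis) | c1c(OCc3ccccc3)cc(OCc3ccccc3)c2c1O[C@H](c1cc(OCc3ccccc3)c(OCc3ccccc3)c(OCc3ccccc3)c1)[C@@H](OC(=O)CCCC(=O)O4)[C@H]2c1c(OCc3ccccc3)cc(OCc3ccccc3)c2c1O[C@H](c1ccc(OCc3ccccc3)c(OCc3ccccc3)c1)[C@@H]4C2 | intermediate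
17 | 3,4-cis-fused 2-methyl-1,3-dioxolan-2-ylium (acetoxonium) ion of tetra-O-benzylflavan, 2,3-trans, as its triflate, not isolated | c3ccccc3COc1cc(OCc3ccccc3)c2c(c1)O[C@H](c1ccc(OCc3ccccc3)c(OCc3ccccc3)c1)[C@H]4OC(C)=[O+][C@H]42.[O-]S(=O)(=O)C(F)(F)F | intermediate
18 | 3-O-acetyl-tetra-O-benzylcatechin-(4α→8)-penta-O-benzylgallocatechin-(4β→8)-tetra-O-benzylcatechin, middle and lower 3-O bridged by glutarate | c3ccccc3COc1cc(OCc3ccccc3)c2c(c1)O[C@H](c1ccc(OCc3ccccc3)c(OCc3ccccc3)c1)[C@@H](OC(C)=O)[C@@H]2c1c(OCc3ccccc3)cc(OCc3ccccc3)c2c1O[C@H](c1cc(OCc3ccccc3)c(OCc3ccccc3)c(OCc3ccccc3)c1)[C@@H](OC(=O)CCCC(=O)O4)[C@H]2c1c(OCc3ccccc3)cc(OCc3ccccc3)c2c1O[C@H](c1ccc(OCc3ccccc3)c(OCc3ccccc3)c1)[C@@H]4C2 | intermediate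
19 | trideca-O-benzyl catechin-(4α→8)-gallocatechin-(4β→8)-catechin (three free 3-OH) | c3ccccc3COc1cc(OCc3ccccc3)c2c(c1)O[C@H](c1ccc(OCc3ccccc3)c(OCc3ccccc3)c1)[C@@H](O)[C@@H]2c1c(OCc3ccccc3)cc(OCc3ccccc3)c2c1O[C@H](c1cc(OCc3ccccc3)c(OCc3ccccc3)c(OCc3ccccc3)c1)[C@@H](O)[C@H]2c1c(OCc3ccccc3)cc(OCc3ccccc3)c2c1O[C@H](c1ccc(OCc3ccccc3)c(OCc3ccccc3)c1)[C@@H](O)C2 | intermediate
20 | catechin-(4α→8)-gallocatechin-(4β→8)-catechin, CNP0302529.2 (upper unit 2,3-trans-3,4-trans, middle unit 2,3-trans-3,4-cis) | Oc1cc(O)c2c(c1)O[C@H](c1ccc(O)c(O)c1)[C@@H](O)[C@@H]2c1c(O)cc(O)c2c1O[C@H](c1cc(O)c(O)c(O)c1)[C@@H](O)[C@H]2c1c(O)cc(O)c2c1O[C@H](c1ccc(O)c(O)c1)[C@@H](O)C2 | target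

**Step count**

Total step count: 14. Longest linear sequence: 8 steps (steps 1 to 5, then 12 to 14).

**Steps most likely to fail**

Step 12. The acyloxycarbenium ion may be arylated directly at the exocyclic carbon before ring A shifts. A 1,2-hydride shift followed by aromatisation to the benzofuran may also compete, and the cation may be consumed by self-condensation. Fallback with known chemistry: setting out from 9, DDQ oxidation in the presence of 2-ethoxyethanol gives (2R,3S,4S)-4-(2-ethoxyethoxy)-tetra-O-benzylcatechin F1. Acetylation (Ac2O, DMAP, pyridine) gives its 3-O-acetate F2. Coupling of F2 with 16 under Yb(OTf)3 or TMSOTf in CH2Cl2 should give the 3,4-trans product through acetate participation. This comes back to the route at 18.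

Step 3. Ring B may migrate instead of ring A (leading to the isoflavone), the iodane may attack the electron-rich arenes, and benzyl ethers may be lost in the acidic medium. Fallback by a different mechanism: setting out from 4, the lithium enolate (LiN(SiMe3)2, −78 °C) is trifluoroacetylated with 2,2,2-trifluoroethyl trifluoroacetate to the 3-trifluoroacetylflavanone F3. Methanesulfonyl azide and Et3N convert F3 into the 3-diazoflavanone F4 (detrifluoroacetylative diazo transfer). Photochemical Wolff rearrangement of F4 in methanol contracts the ring to the ester as a mixture of 5 and its 3-epimer, the cis ester F5. NaOMe in methanol equilibrates F5 to the trans ester, which comes back to the route at 5.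

Step 11. The arene may attack the face of C4 anti to the 3-acyloxy group, the cation may react intermolecularly to give oligomers, or C6 may react in place of C8. Fallback: setting out from 12, with 9 in excess as the nucleophile, intermolecular TMSOTf coupling in CH2Cl2 at low temperature gives both C4 epimers. The 3,4-cis dimer diol, penta-O-benzylgallocatechin-(4β→8)-tetra-O-benzylcatechin F6, is separated by chromatography from the 3,4-trans isomer F7. F6 is bridged with glutaryl dichloride (pyridine, DMAP, high dilution), which comes back to the route at 16.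

**Further compounds**

F1 | step 12 | (2R,3S,4S)-4-(2-ethoxyethoxy)-5,7,3',4'-tetra-O-benzylcatechin | O[C@H]1[C@@H](OCCOCC)c2c(OCc3ccccc3)cc(OCc3ccccc3)cc2O[C@@H]1c1ccc(OCc3ccccc3)c(OCc3ccccc3)c1
F2 | step 12 | 3-O-acetyl-(2R,3S,4S)-4-(2-ethoxyethoxy)-5,7,3',4'-tetra-O-benzylcatechin | CC(=O)O[C@H]1[C@@H](OCCOCC)c2c(OCc3ccccc3)cc(OCc3ccccc3)cc2O[C@@H]1c1ccc(OCc3ccccc3)c(OCc3ccccc3)c1
F3 | step 3 | (2S)-5,7,3',4'-tetrakis(benzyloxy)-3-(trifluoroacetyl)flavanone (C3 not defined, enolised) | c3ccccc3COc1cc(OCc3ccccc3)c2c(c1)O[C@H](c1ccc(OCc3ccccc3)c(OCc3ccccc3)c1)C(C(=O)C(F)(F)F)C2=O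
F4 | step 3 | (2R)-3-diazo-5,7,3',4'-tetrakis(benzyloxy)flavanone (C2 spatially unchanged from the (2S)-flavanone) | c3ccccc3COc1cc(OCc3ccccc3)c2c(c1)O[C@H](c1ccc(OCc3ccccc3)c(OCc3ccccc3)c1)C(=[N+]=[N-])C2=O
F5 | step 3 | methyl (2S,3R)-4,6-bis(benzyloxy)-2-[3,4-bis(benzyloxy)phenyl]-2,3-dihydro-1-benzofuran-3-carboxylate (2,3-cis) | c3ccccc3COc1cc(OCc3ccccc3)c2c(c1)O[C@H](c1ccc(OCc3ccccc3)c(OCc3ccccc3)c1)[C@@H]2C(=O)OC
F6 | step 11 | penta-O-benzylgallocatechin-(4β→8)-tetra-O-benzylcatechin, 3,4-cis, both 3-OH free | c1c(OCc3ccccc3)cc(OCc3ccccc3)c2c1O[C@H](c1cc(OCc3ccccc3)c(OCc3ccccc3)c(OCc3ccccc3)c1)[C@@H](O)[C@H]2c1c(OCc3ccccc3)cc(OCc3ccccc3)c2c1O[C@H](c1ccc(OCc3ccccc3)c(OCc3ccccc3)c1)[C@@H](O)C2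
F7 | step 11 | penta-O-benzylgallocatechin-(4α→8)-tetra-O-benzylcatechin, 3,4-trans, both 3-OH free | c1c(OCc3ccccc3)cc(OCc3ccccc3)c2c1O[C@H](c1cc(OCc3ccccc3)c(OCc3ccccc3)c(OCc3ccccc3)c1)[C@@H](O)[C@@H]2c1c(OCc3ccccc3)cc(OCc3ccccc3)c2c1O[C@H](c1ccc(OCc3ccccc3)c(OCc3ccccc3)c1)[C@@H](O)C2
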